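The C2-symmetric biquinone is cut so that the four carbons spanning the inter-ring bond, C(phenethyl)=C–C=C(phenethyl), become an (E,E)-1,3-diene. The O=C–C(CH3)=C(OH)–C=O segment of each quinone ring (rings A and A′) becomes a squarate-derived cyclobutenone. The key step is a double thermal Moore ring expansion. Both four-membered rings open to dienylketenes and close onto the inner diene carbons. Two fully substituted six-membered rings then flank the diene's central bond, which becomes the tetra-ortho-substituted A–A′ axis, in one operation and with regiochemistry fixed by connectivity. The precursor is a diene-bridged bis(4-hydroxycyclobutenone) without any quinone ring.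

Key step: step 5

Assumption: the target is drawn without configuration at the A–A′ axis, so no control of axial chirality is attempted.

Step 1
Reactants: 1 diisopropyl squarate (3,4-diisopropoxycyclobut-3-ene-1,2-dione)
Product: 3 3-isopropoxy-4-methylcyclobut-3-ene-1,2-dione, via methyl carbinol 2 (not isolated)
Conditions: MeLi (1.05 equiv), THF, −78 °C; then 2 M aq HCl, CH2Cl2, rt
Reagents that add atoms: methyllithium, [Li]C; water, O (supplies the new carbonyl oxygen while the carbinol oxygen leaves as water)
Why: 1,2-addition of an organolithium to a squarate ester, followed by acid-induced ionisation of carbinol 2, capture of the alkoxy-stabilised cation by water and loss of isopropanol, is the standard entry to 3-alkoxy-4-alkylcyclobutenediones; the stereocentre of racemic 2 disappears in 3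

Step 2
Reactants: 4 4-phenylbut-1-yne
Product: 5 (E)-2-bromo-1-iodo-4-phenylbut-1-ene
Conditions: IBr (1.05 equiv), CH2Cl2, −78 to 0 °C, dark
Reagents that add atoms: iodine monobromide, BrI
Why: electrophilic iodobromination of a terminal alkyne runs through a bridged iodonium ion that bromide opens anti at the more substituted carbon, so the Markovnikov alkene with Br and I trans should result, and the unactivated phenyl ring should not compete at low temperature

Step 3
Reactants: 5 (E)-2-bromo-1-iodo-4-phenylbut-1-ene (two molecules)
Product: 7 (3E,5E)-3,6-dibromo-1,8-diphenylocta-3,5-diene, via alkenylboronate 6 (not isolated)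
Conditions: B2pin2 (0.5 equiv), PdCl2(dppf) (5 mol %), K2CO3 (3 equiv), 1,4-dioxane–H2O, 50 °C
Reagents that add atoms: bis(pinacolato)diboron, CC1(C)OB(OC1(C)C)B1OC(C)(C)C(C)(C)O1 (its boryl group is carried by 6 only and is lost again on the way to 7)
Why: in this one-pot Miyaura borylation/Suzuki–Miyaura homocoupling, zerovalent palladium inserts into the C–I bond much faster than into the hindered internal C–Br bond, half of 5 is borylated to 6 and couples with the other half with retention at both alkenes, and the trans placement of palladium and bromine in the alkenylpalladium intermediate rules out syn β-bromide elimination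

Step 4
Reactants: 7 (3E,5E)-3,6-dibromo-1,8-diphenylocta-3,5-diene; 3 3-isopropoxy-4-methylcyclobut-3-ene-1,2-dione (2.2 equiv)
Product: 9 4,4′-[(3E,5E)-1,8-diphenylocta-3,5-diene-3,6-diyl]bis(4-hydroxy-3-isopropoxy-2-methylcyclobut-2-en-1-one) (dl/meso mixture), via dilithiodiene 8 (not isolated)
Conditions: t-BuLi (4.0 equiv), Et2O–THF, −78 °C; then 3 (2.2 equiv), THF, −78 °C; aq NH4Cl
Reagents that add atoms: tert-butyllithium, [Li]C(C)(C)C (its lithium is carried by 8 only)
Why: bromine–lithium exchange of alkenyl bromides with two equivalents of t-BuLi per bromide occurs with retention, and organolithiums add 1,2 to 3-alkoxy-4-alkylcyclobutenediones at the carbonyl next to the alkoxy-bearing carbon because the other carbonyl is a deactivated vinylogous ester; the E,E geometry points each C–Li bond away from the other diene end, so the second lithium cannot attack the first cyclobutenone, and the two new carbinol stereocentres form without control, which is harmless because step 5 erases them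

Step 5
Reactants: 9 diene-bridged bis(4-hydroxycyclobutenone)
Product: 11 4,4′-diisopropoxy-5,5′-dimethyl-2,2′-bis(2-phenylethyl)-[1,1′-bi(cyclohexa-1,4-dien-1-yl)]-3,3′,6,6′-tetrone, via bis-hydroquinone 10 (not isolated)
Conditions: toluene (0.005 M), 110 °C, Ar; then Ag2O (5 equiv), rt
Reagents that add atoms: none
Why: Each 4-hydroxycyclobutenone opens by conrotatory 4π electrocyclic cleavage of the bond between its carbonyl carbon and its carbinol carbon, the hydroxyl rotating outward so that the dienyl arm lies inward on a dienylketene. The ketene carbon then bonds to the adjacent inner CH carbon of the diene in a 6π electrocyclisation, the only ring-closing mode in the step and used once for ring A and once for ring A′, and enolisation of each cyclohexadienone gives bis-hydroquinone 10, which Ag2O dehydrogenates to 11. The closest known reaction type is the thermal Moore ring expansion of 4-alkenyl-4-hydroxycyclobutenones to hydroquinones, applied here at both ends of one diene. Regiochemistry is set by connectivity: the carbinol carbon, which neighbours C–OiPr, already carries the phenethyl-bearing carbon, and the ketene carbon, which neighbours C–CH3, can reach only the CH carbon, so phenethyl ends beside the carbonyl flanked by oxygen and the A–A′ bond beside the carbonyl flanked by methyl. The selectivity needed is 6π closure over 8π closure and over trapping of the ketene by hydroxyl groups; the E alkene geometry leaves only hydrogen on the inside of each closing terminus and holds the far end of the diene out of reach, and high dilution handles the rest. No stereocentre is created, the two carbinol stereocentres of 9 are erased, and the A–A′ axis forms without control.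

Step 6
Reactants: 11 bis(isopropoxyquinone)
Product: 12 4,4′-dihydroxy-5,5′-dimethyl-2,2′-bis(2-phenylethyl)-[1,1′-bi(cyclohexa-1,4-dien-1-yl)]-3,3′,6,6′-tetrone (CNP0136737.0)
Conditions: BCl3 (6 equiv), CH2Cl2, −78 to 0 °C; then H2O
Reagents that add atoms: none
Why: in this Lewis acid dealkylation of a secondary alkyl ether, BCl3 chelates the quinone carbonyl and the adjacent ether oxygen and chloride removes the isopropyl group by alkyl–oxygen cleavage, as in the selective cleavage of isopropyl aryl ethers, while the methyl, phenethyl and quinone carbons stay untouched and no stereocentre is involved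

Compound list
1 | diisopropyl squarate (3,4-diisopropoxycyclobut-3-ene-1,2-dione) | CC(C)OC1=C(OC(C)C)C(=O)C1=O | starting material
2 | 4-hydroxy-2,3-diisopropoxy-4-methylcyclobut-2-en-1-one (racemic) | CC(C)OC1=C(OC(C)C)C(C)(O)C1=O | intermediate
3 | 3-isopropoxy-4-methylcyclobut-3-ene-1,2-dione | CC1=C(OC(C)C)C(=O)C1=O | intermediate
4 | 4-phenylbut-1-yne | C#CCCc1ccccc1 | starting material
5 | (E)-2-bromo-1-iodo-4-phenylbut-1-ene | I/C=C(/Br)CCc1ccccc1 | intermediate
6 | 2-[(E)-2-bromo-4-phenylbut-1-en-1-yl]-4,4,5,5-tetramethyl-1,3,2-dioxaborolane | CC1(C)OB(OC1(C)C)/C=C(/Br)CCc1ccccc1 | intermediate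
7 | (3E,5E)-3,6-dibromo-1,8-diphenylocta-3,5-diene | Br/C(CCc1ccccc1)=C/C=C(/Br)CCc1ccccc1 | intermediate
8 | 3,6-dilithio-1,8-diphenylocta-3,5-diene, each lithium trans to the neighbouring alkene carbon (geometry of 7 retained; 3Z,5Z by descriptor because carbon outranks lithium) | [Li]/C(CCc1ccccc1)=C/C=C(/[Li])CCc1ccccc1 | intermediate
9 | 4,4′-[(3E,5E)-1,8-diphenylocta-3,5-diene-3,6-diyl]bis(4-hydroxy-3-isopropoxy-2-methylcyclobut-2-en-1-one), dl/meso mixture at the two carbinol carbons | O=C1C(C)=C(OC(C)C)C1(O)/C(CCc1ccccc1)=C/C=C(/C1(O)C(OC(C)C)=C(C)C1=O)CCc1ccccc1 | intermediate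
10 | 4,4′-diisopropoxy-5,5′-dimethyl-2,2′-bis(2-phenylethyl)biphenyl-3,3′,6,6′-tetrol | Cc1c(O)c(-c2c(O)c(C)c(OC(C)C)c(O)c2CCc2ccccc2)c(CCc2ccccc2)c(O)c1OC(C)C | intermediate
11 | 4,4′-diisopropoxy-5,5′-dimethyl-2,2′-bis(2-phenylethyl)-[1,1′-bi(cyclohexa-1,4-dien-1-yl)]-3,3′,6,6′-tetrone | CC1=C(OC(C)C)C(=O)C(CCc2ccccc2)=C(C2=C(CCc3ccccc3)C(=O)C(OC(C)C)=C(C)C2=O)C1=O | intermediate
12 | 4,4′-dihydroxy-5,5′-dimethyl-2,2′-bis(2-phenylethyl)-[1,1′-bi(cyclohexa-1,4-dien-1-yl)]-3,3′,6,6′-tetrone (CNP0136737.0) | CC1=C(O)C(=O)C(CCc2ccccc2)=C(C2=C(CCc3ccccc3)C(=O)C(O)=C(C)C2=O)C1=O | target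

Total step count: 6. Longest linear sequence: 5 steps (4 → 5 → 7 → 9 → 11 → 12).

Steps most likely to fail

Step 3. Three processes could erode the homocoupling: competing insertion of palladium into the C–Br bonds followed by oligomerisation, reductive loss of the two trans halogens back to the alkyne, and protodeborylation of the alkenylboronate.
- The fallback sets out from 4 and comes back at 8. It makes the central bond first and installs the outer metal afterwards.
- Glaser–Hay coupling of 4 (CuCl, TMEDA, air, acetone) should give 1,8-diphenylocta-3,5-diyne F1.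
- Twofold copper-catalysed hydroboration follows (B2pin2, CuCl, Xantphos, NaOt-Bu, MeOH, THF). Syn borylcupration places copper next to the remaining unsaturation and boron on the outer carbon. This should give 2,2′-[(3Z,5Z)-1,8-diphenylocta-3,5-diene-3,6-diyl]bis(4,4,5,5-tetramethyl-1,3,2-dioxaborolane) F2, with boron trans to the neighbouring alkene carbon.
- Iododeboronation with retention (aq NaOH, then I2, THF, 0 °C) should give (3E,5E)-3,6-diiodo-1,8-diphenylocta-3,5-diene F3.
- Iodine–lithium exchange (t-BuLi, Et2O, −78 °C) delivers 8.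

Step 4. Three processes could stop the sequence at one-sided addition: incomplete second halogen–lithium exchange, poor solubility of the dilithium reagent, and proton transfer from the acidic ring methyl of 3 to the hindered alkenyllithium.
- The fallback sets out from 4 (with 3 as partner) and comes back at 11. It uses a monolithium reagent and forges the A–A′ bond last.
- Markovnikov hydrobromination of 4 (B-bromo-9-BBN, CH2Cl2, 0 °C; then AcOH) should give 2-bromo-4-phenylbut-1-ene F4.
- Bromine–lithium exchange (t-BuLi) and addition to 3 should give 4-hydroxy-3-isopropoxy-2-methyl-4-(4-phenylbut-1-en-2-yl)cyclobut-2-en-1-one F5.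
- The same thermal four-to-six ring expansion followed by Ag2O should give 2-isopropoxy-3-methyl-6-(2-phenylethyl)-1,4-benzoquinone F6.
- The only free ring position of F6 is brominated by addition–elimination (Br2, CH2Cl2; then Et3N) to 5-bromo-2-isopropoxy-3-methyl-6-(2-phenylethyl)-1,4-benzoquinone F7.
- Stille–Kelly reductive homocoupling (Me3SnSnMe3, Pd(PPh3)4, 1,4-dioxane, 100 °C) joins two molecules of F7 to 11.

Step 5. The second 6π closure takes place at a crowded terminus. It may become slow enough for the ketene to be diverted by intermolecular acylation of phenolic hydroxyl groups.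
- The fallback sets out from 3 and comes back at 11. It uses an unhindered linchpin and adds the phenethyl groups afterwards.
- (1E,3E)-1,4-diiodobuta-1,3-diene F8 is lithiated (t-BuLi, Et2O, −78 °C) and added to 3. This should give 4,4′-[(1E,3E)-buta-1,3-diene-1,4-diyl]bis(4-hydroxy-3-isopropoxy-2-methylcyclobut-2-en-1-one) F9.
- Double ring expansion (toluene, 110 °C) and Ag2O should give 4,4′-diisopropoxy-5,5′-dimethyl-[1,1′-bi(cyclohexa-1,4-dien-1-yl)]-3,3′,6,6′-tetrone F10.
- A twofold Jacobsen–Torssell decarboxylative radical alkylation (3-phenylpropanoic acid, AgNO3 catalytic, (NH4)2S2O8, MeCN–H2O, 70 °C) places 2-phenylethyl on the two remaining ring C–H positions to give 11.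

Further compounds
F1 | step 3 | 1,8-diphenylocta-3,5-diyne | c1ccccc1CCC#CC#CCCc1ccccc1
F2 | step 3 | 2,2′-[(3Z,5Z)-1,8-diphenylocta-3,5-diene-3,6-diyl]bis(4,4,5,5-tetramethyl-1,3,2-dioxaborolane) | CC1(C)OB(OC1(C)C)/C(CCc1ccccc1)=C/C=C(/B1OC(C)(C)C(C)(C)O1)CCc1ccccc1
F3 | step 3 | (3E,5E)-3,6-diiodo-1,8-diphenylocta-3,5-diene | I/C(CCc1ccccc1)=C/C=C(/I)CCc1ccccc1
F4 | step 4 | 2-bromo-4-phenylbut-1-ene | C=C(Br)CCc1ccccc1
F5 | step 4 | 4-hydroxy-3-isopropoxy-2-methyl-4-(4-phenylbut-1-en-2-yl)cyclobut-2-en-1-one (racemic) | C=C(CCc1ccccc1)C1(O)C(OC(C)C)=C(C)C1=O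
F6 | step 4 | 2-isopropoxy-3-methyl-6-(2-phenylethyl)-1,4-benzoquinone | CC1=C(OC(C)C)C(=O)C(CCc2ccccc2)=CC1=O
F7 | step 4 | 5-bromo-2-isopropoxy-3-methyl-6-(2-phenylethyl)-1,4-benzoquinone | CC1=C(OC(C)C)C(=O)C(CCc2ccccc2)=C(Br)C1=O
F8 | step 5 | (1E,3E)-1,4-diiodobuta-1,3-diene | I/C=C/C=C/I
F9 | step 5 | 4,4′-[(1E,3E)-buta-1,3-diene-1,4-diyl]bis(4-hydroxy-3-isopropoxy-2-methylcyclobut-2-en-1-one) (dl/meso mixture) | CC1=C(OC(C)C)C(O)(/C=C/C=C/C2(O)C(OC(C)C)=C(C)C2=O)C1=O
F10 | step 5 | 4,4′-diisopropoxy-5,5′-dimethyl-[1,1′-bi(cyclohexa-1,4-dien-1-yl)]-3,3′,6,6′-tetrone | CC1=C(OC(C)C)C(=O)C=C(C2=CC(=O)C(OC(C)C)=C(C)C2=O)C1=O
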